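The route rests on cutting the C2–C3 bond of the side chain (C1 = alkylidene carbon on C5 of the tetronic acid ring, ring A; C13 = ketone carbon on the furan, ring B). The only stereocentre, C2, is a CH(CH3) between the unfunctionalised C3 methylene and sp2 carbon C1, so it maps onto a chiral ethyl carbenoid (from ethanol) inserted into a primary C–B bond. In one operation the key step forms C2–C3, sets C2 as S and leaves a C2–B bond for later stereospecific exchange into C2–C1. Its precursor is an achiral primary pinacol boronate carrying the (E,E)-skipped diene and the 3-furyl ketone as a dioxolane.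

Key step: step 8

Remark: the exocyclic alkene on ring A is taken as E (C2 cis to the C4 hydroxyl), as the SMILES encodes.

**Step 1**
Reactants: 1 ethyl 3-(furan-3-yl)-3-oxopropanoate; 2 (E)-4-chloro-3-methylbut-2-en-1-yl acetate
Product: 3 ethyl (4E)-6-acetoxy-2-(furan-3-carbonyl)-4-methylhex-4-enoate (racemic at C2)
Conditions: K2CO3, NaI (cat.), acetone, reflux
Reagents that add atoms: none
Why: Acetoacetic-ester-type C-alkylation, in which the soft potassium enolate of 1 displaces the primary allylic chloride of 2 in an iodide-catalysed SN2 reaction that should leave the acetate and the E alkene untouched.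

**Step 2**
Reactants: 3 ethyl (4E)-6-acetoxy-2-(furan-3-carbonyl)-4-methylhex-4-enoate
Product: 5 (4E)-1-(furan-3-yl)-6-hydroxy-4-methylhex-4-en-1-one, via keto acid 4 (not isolated)
Conditions: NaOH, EtOH/H2O, rt; then 1 M HCl to pH 3, 45 °C
Reagents that add atoms: none
Why: Ketonic hydrolysis of the acetoacetic ester synthesis, in which hydroxide saponifies the ethyl ester and the acetate and the β-keto acid 4 freed on acidification should lose CO2 on gentle warming.

**Step 3**
Reactants: 5 (4E)-1-(furan-3-yl)-6-hydroxy-4-methylhex-4-en-1-one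
Product: 7 (2E)-5-[2-(furan-3-yl)-1,3-dioxolan-2-yl]-3-methylpent-2-en-1-ol, via TMS ether 6 (not isolated)
Conditions: (TMSOCH2)2, TMSOTf (cat.), CH2Cl2, −78 → 0 °C; pyridine; then K2CO3 (cat.), MeOH, rt
Reagents that add atoms: 1,2-bis(trimethylsilyloxy)ethane, C[Si](C)(C)OCCO[Si](C)(C)C
Why: Noyori ketalisation is aprotic and cold, so the ionisation-prone allylic alcohol (silylated in passing) and the furan should survive, and basic methanolysis then frees the hydroxyl.

**Step 4**
Reactants: 7 (2E)-5-[2-(furan-3-yl)-1,3-dioxolan-2-yl]-3-methylpent-2-en-1-ol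
Product: 9 2-[(3E)-5-chloro-3-methylpent-3-en-1-yl]-2-(furan-3-yl)-1,3-dioxolane, via mesylate 8 (not isolated)
Conditions: MsCl, LiCl, 2,4,6-collidine, DMF, 0 °C
Reagents that add atoms: lithium chloride, [Li+].[Cl-]
Why: Collington–Meyers chlorination, in which the allylic mesylate formed in situ is displaced by chloride in an SN2 reaction that should give the primary allylic chloride without allylic transposition under buffered, ketal-safe conditions.

**Step 5**
Reactants: 10 5-chloropent-1-yne; 9 2-[(3E)-5-chloro-3-methylpent-3-en-1-yl]-2-(furan-3-yl)-1,3-dioxolane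
Product: 12 2-[(3E,6E)-10-chloro-3,7-dimethyldeca-3,6-dien-1-yl]-2-(furan-3-yl)-1,3-dioxolane, via alkenylalane 11 (not isolated)
Conditions: 10, Me3Al, Cp2ZrCl2 (cat.), ClCH2CH2Cl, rt; volatiles removed; then 9, Pd(PPh3)4 (cat.), THF, rt
Reagents that add atoms: trimethylaluminium, C[Al](C)C
Why: Negishi carboalumination (Zr-catalysed syn addition of Me–Al to the terminal alkyne) should give the (E)-alkenylalane 11, and Pd-catalysed alkenyl–allyl cross-coupling then joins it to the primary terminus of 9 with retention of both alkene geometries, the unactivated alkyl chloride being inert to both stages.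

**Step 6**
Reactants: 12 2-[(3E,6E)-10-chloro-3,7-dimethyldeca-3,6-dien-1-yl]-2-(furan-3-yl)-1,3-dioxolane
Product: 13 2-{(4E,7E)-10-[2-(furan-3-yl)-1,3-dioxolan-2-yl]-4,8-dimethyldeca-4,7-dien-1-yl}-4,4,5,5-tetramethyl-1,3,2-dioxaborolane
Conditions: B2pin2, CuCl (cat.), Xantphos (cat.), KOtBu, THF, rt
Reagents that add atoms: bis(pinacolato)diboron, CC1(C)OB(OC1(C)C)B1OC(C)(C)C(C)(C)O1
Why: Copper-catalysed boryl substitution of an unactivated primary alkyl halide with B2pin2 should replace chloride by Bpin without touching the ketal, the furan or the trisubstituted alkenes.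

**Step 7**
Reactants: 14 ethanol; 15 N,N-diisopropylcarbamoyl chloride
Product: 16 ethyl N,N-diisopropylcarbamate
Conditions: Et3N, CH2Cl2, reflux
Reagents that add atoms: none
Why: O-Carbamoylation of a primary alcohol by the carbamoyl chloride (nucleophilic acyl substitution) gives the carbamate needed for directed lithiation.

**Step 8**
Reactants: 16 ethyl N,N-diisopropylcarbamate; 13 2-{(4E,7E)-10-[2-(furan-3-yl)-1,3-dioxolan-2-yl]-4,8-dimethyldeca-4,7-dien-1-yl}-4,4,5,5-tetramethyl-1,3,2-dioxaborolane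
Product: 19 2-{(2S,6E,9E)-12-[2-(furan-3-yl)-1,3-dioxolan-2-yl]-6,10-dimethyldodeca-6,9-dien-2-yl}-4,4,5,5-tetramethyl-1,3,2-dioxaborolane, via lithiated carbamate 17 (not isolated), via boronate complex 18 (not isolated)
Conditions: 16, (+)-sparteine, s-BuLi, Et2O, −78 °C; then 13, −78 °C; then MgBr2·OEt2, reflux; aq. NH4Cl
Reagents that add atoms: none
Why: s-BuLi/(+)-sparteine removes the pro-R hydrogen of 16 to give the configurationally stable (R)-carbenoid 17, which attacks boron of 13 with retention to give ate complex 18; MgBr2-assisted 1,2-metallate rearrangement then moves the chain CH2 from boron to carbon antiperiplanar to the departing carbamate, with inversion, forming C2–C3. The closest known reaction type is the Hoppe lithiation of O-alkyl carbamates coupled with homologation of pinacol boronic esters (lithiation–borylation). No ring is closed. The new stereocentre C2 (S) is set by the reagent alone, since 13 is achiral: retention at boron followed by inversion in the migration turns the (R)-carbenoid into the (S)-boronate. The step needs chemoselectivity for boron over the furan C–H bonds, the ketal and the skipped diene, which is secured by finishing the deprotonation of 16 before 13 is added so that 13 never meets s-BuLi; it also needs carbon rather than oxygen migration, which the unhindered primary alkyl group and MgBr2 favour.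

**Step 9**
Reactants: 19 2-{(2S,6E,9E)-12-[2-(furan-3-yl)-1,3-dioxolan-2-yl]-6,10-dimethyldodeca-6,9-dien-2-yl}-4,4,5,5-tetramethyl-1,3,2-dioxaborolane
Product: 22 2-[(3E,6E,11S)-12-bromo-3,7,11-trimethyltrideca-3,6,12-trien-1-yl]-2-(furan-3-yl)-1,3-dioxolane, via bromovinyl boronate complex 20 (not isolated), via iodo boronate 21 (not isolated)
Conditions: CH2=CHBr, LiN(iPr)2, THF, −78 °C (in situ trapping); then I2, MeOH, −78 °C; NaOMe, MeOH, −78 °C → rt
Reagents that add atoms: vinyl bromide, C=CBr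
Why: Zweifel olefination in its deborylative-alkynylation form, in which 1-bromovinyllithium adds to boron, iodination of the vinyl group triggers 1,2-migration of the secondary alkyl group with retention at the stereocentre, and methoxide-induced anti elimination of boron and iodide should give the 2-bromoalkene.

**Step 10**
Reactants: 22 2-[(3E,6E,11S)-12-bromo-3,7,11-trimethyltrideca-3,6,12-trien-1-yl]-2-(furan-3-yl)-1,3-dioxolane
Product: 25 methyl (4S,8E,11E)-14-[2-(furan-3-yl)-1,3-dioxolan-2-yl]-4,8,12-trimethyltetradeca-8,11-dien-2-ynoate, via terminal alkyne 23 (not isolated), via lithium acetylide 24 (not isolated)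
Conditions: LiN(iPr)2 (2.2 equiv), THF, −78 → −40 °C; then ClCO2Me, −78 °C → rt
Reagents that add atoms: methyl chloroformate, COC(=O)Cl
Why: E2 dehydrobromination by LiN(iPr)2 gives alkyne 23, a second equivalent forms acetylide 24, and C-acylation with methyl chloroformate gives the ynoate, the propargylic stereocentre being far less acidic than the acetylenic C–H.

**Step 11**
Reactants: 25 methyl (4S,8E,11E)-14-[2-(furan-3-yl)-1,3-dioxolan-2-yl]-4,8,12-trimethyltetradeca-8,11-dien-2-ynoate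
Product: 27 methyl (2E,4S,8E,11E)-14-[2-(furan-3-yl)-1,3-dioxolan-2-yl]-2-iodo-4,8,12-trimethyltetradeca-2,8,11-trienoate, via vinylstannane 26 (not isolated)
Conditions: Bu3SnH, Pd(PPh3)4 (cat.), THF, 0 °C → rt; then I2, NaHCO3, CH2Cl2, 0 °C
Reagents that add atoms: iodine, II
Why: Pd-catalysed hydrostannation of a 2-alkynoate is a syn addition that places tin on the α-carbon, so the side chain ends cis to the ester, and iododestannylation proceeds with retention, fixing the geometry that becomes the E-alkylidene.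

**Step 12**
Reactants: 27 methyl (2E,4S,8E,11E)-14-[2-(furan-3-yl)-1,3-dioxolan-2-yl]-2-iodo-4,8,12-trimethyltetradeca-2,8,11-trienoate
Product: 28 methyl (2E,4S,8E,11E)-14-[2-(furan-3-yl)-1,3-dioxolan-2-yl]-4,8,12-trimethyl-2-(propanoyloxy)tetradeca-2,8,11-trienoate
Conditions: EtCO2H, Cs2CO3, CuI (cat.), 1,10-phenanthroline (cat.), toluene, 80 °C
Reagents that add atoms: propanoic acid, CCC(=O)O
Why: Ullmann-type C(sp2)–O coupling of a vinyl iodide with a carboxylate is a known way to enol esters with retention of alkene geometry, and the electron-poor α-iodo enoate should add oxidatively to monovalent copper readily.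

**Step 13**
Reactants: 28 methyl (2E,4S,8E,11E)-14-[2-(furan-3-yl)-1,3-dioxolan-2-yl]-4,8,12-trimethyl-2-(propanoyloxy)tetradeca-2,8,11-trienoate
Product: 30 (5E)-5-[(2S,6E,9E)-13-(furan-3-yl)-2,6,10-trimethyl-13-oxotrideca-6,9-dien-1-ylidene]-4-hydroxy-3-methylfuran-2(5H)-one, via lithium tetronate 29 (not isolated)
Conditions: LiN(SiMe3)2 (2.5 equiv), THF, −78 → 0 °C; then 1 M HCl, THF, rt
Reagents that add atoms: water, O
Why: Dieckmann condensation (intramolecular Claisen, 5-exo-trig) of the propionate enolate onto the geminal methyl ester closes ring A without touching the alkene geometry set in step 11, and dilute aqueous acid then protonates tetronate 29 and hydrolyses the dioxolane to the furyl ketone.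

**Compound list**

1 | ethyl 3-(furan-3-yl)-3-oxopropanoate | CCOC(=O)CC(=O)c1ccoc1 | starting material
2 | (E)-4-chloro-3-methylbut-2-en-1-yl acetate | CC(=O)OC/C=C(\C)CCl | starting material
3 | ethyl (4E)-6-acetoxy-2-(furan-3-carbonyl)-4-methylhex-4-enoate | CCOC(=O)C(C/C(C)=C/COC(C)=O)C(=O)c1ccoc1 | intermediate
4 | (4E)-2-(furan-3-carbonyl)-6-hydroxy-4-methylhex-4-enoic acid | OC(=O)C(C/C(C)=C/CO)C(=O)c1ccoc1 | intermediate
5 | (4E)-1-(furan-3-yl)-6-hydroxy-4-methylhex-4-en-1-one | O=C(CC/C(C)=C/CO)c1ccoc1 | intermediate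
6 | trimethyl{[(2E)-5-(2-(furan-3-yl)-1,3-dioxolan-2-yl)-3-methylpent-2-en-1-yl]oxy}silane | C[Si](C)(C)OC/C=C(\C)CCC1(c2ccoc2)OCCO1 | intermediate
7 | (2E)-5-[2-(furan-3-yl)-1,3-dioxolan-2-yl]-3-methylpent-2-en-1-ol | OC/C=C(\C)CCC1(c2ccoc2)OCCO1 | intermediate
8 | (2E)-5-[2-(furan-3-yl)-1,3-dioxolan-2-yl]-3-methylpent-2-en-1-yl methanesulfonate | CS(=O)(=O)OC/C=C(\C)CCC1(c2ccoc2)OCCO1 | intermediate
9 | 2-[(3E)-5-chloro-3-methylpent-3-en-1-yl]-2-(furan-3-yl)-1,3-dioxolane | ClC/C=C(\C)CCC1(c2ccoc2)OCCO1 | intermediate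
10 | 5-chloropent-1-yne | C#CCCCCl | starting material
11 | [(1E)-5-chloro-2-methylpent-1-en-1-yl]dimethylalane | C[Al](C)/C=C(\C)CCCCl | intermediate
12 | 2-[(3E,6E)-10-chloro-3,7-dimethyldeca-3,6-dien-1-yl]-2-(furan-3-yl)-1,3-dioxolane | ClCCC/C(C)=C/C/C=C(\C)CCC1(c2ccoc2)OCCO1 | intermediate
13 | 2-{(4E,7E)-10-[2-(furan-3-yl)-1,3-dioxolan-2-yl]-4,8-dimethyldeca-4,7-dien-1-yl}-4,4,5,5-tetramethyl-1,3,2-dioxaborolane | CC1(C)OB(CCC/C(C)=C/C/C=C(\C)CCC2(c3ccoc3)OCCO2)OC1(C)C | intermediate
14 | ethanol | CCO | starting material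
15 | N,N-diisopropylcarbamoyl chloride | CC(C)N(C(C)C)C(=O)Cl | starting material
16 | ethyl N,N-diisopropylcarbamate | CCOC(=O)N(C(C)C)C(C)C | intermediate
17 | (R)-1-lithioethyl N,N-diisopropylcarbamate as its (+)-sparteine complex | [Li][C@H](C)OC(=O)N(C(C)C)C(C)C | intermediate
18 | lithium [(1R)-1-(diisopropylcarbamoyloxy)ethyl]{(4E,7E)-10-[2-(furan-3-yl)-1,3-dioxolan-2-yl]-4,8-dimethyldeca-4,7-dien-1-yl}(pinacolato)borate | [Li+].CC1(C)O[B-](CCC/C(C)=C/C/C=C(\C)CCC2(c3ccoc3)OCCO2)([C@H](C)OC(=O)N(C(C)C)C(C)C)OC1(C)C | intermediate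
19 | 2-{(2S,6E,9E)-12-[2-(furan-3-yl)-1,3-dioxolan-2-yl]-6,10-dimethyldodeca-6,9-dien-2-yl}-4,4,5,5-tetramethyl-1,3,2-dioxaborolane | CC1(C)OB([C@@H](C)CCC/C(C)=C/C/C=C(\C)CCC2(c3ccoc3)OCCO2)OC1(C)C | intermediate
20 | lithium (1-bromovinyl){(2S,6E,9E)-12-[2-(furan-3-yl)-1,3-dioxolan-2-yl]-6,10-dimethyldodeca-6,9-dien-2-yl}(pinacolato)borate | [Li+].CC1(C)O[B-](C(Br)=C)([C@@H](C)CCC/C(C)=C/C/C=C(\C)CCC2(c3ccoc3)OCCO2)OC1(C)C | intermediate
21 | 2-{(3S,7E,10E)-2-bromo-13-[2-(furan-3-yl)-1,3-dioxolan-2-yl]-1-iodo-3,7,11-trimethyltrideca-7,10-dien-2-yl}-4,4,5,5-tetramethyl-1,3,2-dioxaborolane (C2 unassigned) | CC1(C)OB(C(Br)(CI)[C@@H](C)CCC/C(C)=C/C/C=C(\C)CCC2(c3ccoc3)OCCO2)OC1(C)C | intermediate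
22 | 2-[(3E,6E,11S)-12-bromo-3,7,11-trimethyltrideca-3,6,12-trien-1-yl]-2-(furan-3-yl)-1,3-dioxolane | C=C(Br)[C@@H](C)CCC/C(C)=C/C/C=C(\C)CCC1(c2ccoc2)OCCO1 | intermediate
23 | 2-(furan-3-yl)-2-[(3E,6E,11S)-3,7,11-trimethyltrideca-3,6-dien-12-yn-1-yl]-1,3-dioxolane | C#C[C@@H](C)CCC/C(C)=C/C/C=C(\C)CCC1(c2ccoc2)OCCO1 | intermediate
24 | lithium (3S,7E,10E)-13-[2-(furan-3-yl)-1,3-dioxolan-2-yl]-3,7,11-trimethyltrideca-7,10-dien-1-yn-1-ide | [Li]C#C[C@@H](C)CCC/C(C)=C/C/C=C(\C)CCC1(c2ccoc2)OCCO1 | intermediate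
25 | methyl (4S,8E,11E)-14-[2-(furan-3-yl)-1,3-dioxolan-2-yl]-4,8,12-trimethyltetradeca-8,11-dien-2-ynoate | COC(=O)C#C[C@@H](C)CCC/C(C)=C/C/C=C(\C)CCC1(c2ccoc2)OCCO1 | intermediate
26 | methyl (2E,4S,8E,11E)-14-[2-(furan-3-yl)-1,3-dioxolan-2-yl]-4,8,12-trimethyl-2-(tributylstannyl)tetradeca-2,8,11-trienoate | COC(=O)/C(=C\[C@@H](C)CCC/C(C)=C/C/C=C(\C)CCC1(c2ccoc2)OCCO1)[Sn](CCCC)(CCCC)CCCC | intermediate
27 | methyl (2E,4S,8E,11E)-14-[2-(furan-3-yl)-1,3-dioxolan-2-yl]-2-iodo-4,8,12-trimethyltetradeca-2,8,11-trienoate | COC(=O)/C(I)=C\[C@@H](C)CCC/C(C)=C/C/C=C(\C)CCC1(c2ccoc2)OCCO1 | intermediate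
28 | methyl (2E,4S,8E,11E)-14-[2-(furan-3-yl)-1,3-dioxolan-2-yl]-4,8,12-trimethyl-2-(propanoyloxy)tetradeca-2,8,11-trienoate | COC(=O)/C(OC(=O)CC)=C\[C@@H](C)CCC/C(C)=C/C/C=C(\C)CCC1(c2ccoc2)OCCO1 | intermediate
29 | lithium salt of (5E)-5-{(2S,6E,9E)-12-[2-(furan-3-yl)-1,3-dioxolan-2-yl]-2,6,10-trimethyldodeca-6,9-dien-1-ylidene}-4-hydroxy-3-methylfuran-2(5H)-one | [Li+].CC1=C([O-])/C(=C\[C@@H](C)CCC/C(C)=C/C/C=C(\C)CCC2(c3ccoc3)OCCO2)OC1=O | intermediate
30 | (5E)-5-[(2S,6E,9E)-13-(furan-3-yl)-2,6,10-trimethyl-13-oxotrideca-6,9-dien-1-ylidene]-4-hydroxy-3-methylfuran-2(5H)-one (CNP0018619.1) | CC1=C(O)/C(=C\[C@@H](C)CCC/C(C)=C/C/C=C(\C)CCC(=O)c2ccoc2)OC1=O | target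

**Step count and risks**

Total step count: 13. Longest linear sequence: 12 steps (steps 1–6 and 8–13, from 1); step 7 is a one-step side branch.

Steps most likely to fail:

Step 12 (C–O coupling). The vinyl iodide may undergo reductive homocoupling or protodeiodination on copper, C–O bond formation with the weakly nucleophilic carboxylate may be slow, and the α-iodo enoate may lose its geometry by addition–elimination under the basic, warm conditions. The fallback sets out from alkynoate 25 and returns at enol propionate 28. CuH-catalysed syn-hydroboration of the ynoate with pinacolborane ([(Ph3P)CuH]6 cat., HBpin, THF, rt) places boron on the α-carbon with the same syn geometry and should give methyl (2Z,4S,8E,11E)-14-[2-(furan-3-yl)-1,3-dioxolan-2-yl]-4,8,12-trimethyl-2-(pinacolboryl)tetradeca-2,8,11-trienoate F1. Brief treatment with KHF2 in MeOH/H2O converts it into the potassium alkenyltrifluoroborate F2. Chan–Lam-type oxidative coupling of F2 with propanoic acid (CuBr cat., DMAP, 4 Å molecular sieves, O2, CH2Cl2, 60 °C) should then give 28 with retention of geometry.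

Step 8 (key step). Boronate complex 18 may rearrange sluggishly, MgBr2 may open the dioxolane during the long reflux, oxygen migration may compete, and enantioselection in the deprotonation may be incomplete. The fallback sets out from boronate 13 and ethanol 14 and returns at 19. Ethanol is acylated with 2,4,6-triisopropylbenzoyl chloride to ethyl 2,4,6-triisopropylbenzoate F3. This is lithiated with s-BuLi/(+)-sparteine and quenched with Me3SnCl to give (R)-1-(trimethylstannyl)ethyl 2,4,6-triisopropylbenzoate F4, which is brought to a single enantiomer by recrystallisation. Tin–lithium exchange with n-BuLi (Et2O, −78 °C, retention) releases sparteine-free (R)-1-lithioethyl 2,4,6-triisopropylbenzoate F5, which adds to 13 to give boronate complex F6. The better benzoate leaving group should allow the 1,2-migration on warming to 35 °C without any Lewis acid, giving 19 with the same stereochemical course.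

Step 9 (alkynylation, first half). The thermally fragile bromovinyl carbenoid may decompose before it reaches the hindered secondary boronate, iodine may attack the skipped diene or the furan, and migration of the secondary group may be incomplete. The fallback sets out from 19 and returns at alkyne 23. Matteson homologation with LiCH2Cl made in situ (BrCH2Cl, n-BuLi, THF, −78 °C → rt) inserts one CH2 with retention to give 2-{(2R,6E,9E)-12-[2-(furan-3-yl)-1,3-dioxolan-2-yl]-2,6,10-trimethyldodeca-6,9-dien-1-yl}-4,4,5,5-tetramethyl-1,3,2-dioxaborolane F7. Oxidation with NaBO3·4H2O (THF/H2O) gives the (2S)-alcohol F8, and Dess–Martin periodinane with NaHCO3 gives the (2S)-aldehyde F9. Seyferth–Gilbert homologation with the Ohira–Bestmann reagent (K2CO3, MeOH, 0 °C) gives 23, which is isolated, deprotonated with LiN(iPr)2 and carboxylated with ClCO2Me as in step 10 to reach 25.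

**Further compounds**

F1 | step 12 | methyl (2Z,4S,8E,11E)-14-[2-(furan-3-yl)-1,3-dioxolan-2-yl]-4,8,12-trimethyl-2-(4,4,5,5-tetramethyl-1,3,2-dioxaborolan-2-yl)tetradeca-2,8,11-trienoate | COC(=O)/C(B1OC(C)(C)C(C)(C)O1)=C\[C@@H](C)CCC/C(C)=C/C/C=C(\C)CCC2(c3ccoc3)OCCO2
F2 | step 12 | potassium trifluoro[(2Z,4S,8E,11E)-14-(2-(furan-3-yl)-1,3-dioxolan-2-yl)-1-methoxy-4,8,12-trimethyl-1-oxotetradeca-2,8,11-trien-2-yl]borate | [K+].COC(=O)/C([B-](F)(F)F)=C\[C@@H](C)CCC/C(C)=C/C/C=C(\C)CCC1(c2ccoc2)OCCO1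
F3 | step 8 | ethyl 2,4,6-triisopropylbenzoate | CCOC(=O)c1c(C(C)C)cc(C(C)C)cc1C(C)C
F4 | step 8 | (R)-1-(trimethylstannyl)ethyl 2,4,6-triisopropylbenzoate | C[Sn](C)(C)[C@H](C)OC(=O)c1c(C(C)C)cc(C(C)C)cc1C(C)C
F5 | step 8 | (R)-1-lithioethyl 2,4,6-triisopropylbenzoate | [Li][C@H](C)OC(=O)c1c(C(C)C)cc(C(C)C)cc1C(C)C
F6 | step 8 | lithium {(4E,7E)-10-[2-(furan-3-yl)-1,3-dioxolan-2-yl]-4,8-dimethyldeca-4,7-dien-1-yl}[(1R)-1-(2,4,6-triisopropylbenzoyloxy)ethyl](pinacolato)borate | [Li+].CC1(C)O[B-](CCC/C(C)=C/C/C=C(\C)CCC2(c3ccoc3)OCCO2)([C@H](C)OC(=O)c4c(C(C)C)cc(C(C)C)cc4C(C)C)OC1(C)C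
F7 | step 9 | 2-{(2R,6E,9E)-12-[2-(furan-3-yl)-1,3-dioxolan-2-yl]-2,6,10-trimethyldodeca-6,9-dien-1-yl}-4,4,5,5-tetramethyl-1,3,2-dioxaborolane | CC1(C)OB(C[C@@H](C)CCC/C(C)=C/C/C=C(\C)CCC2(c3ccoc3)OCCO2)OC1(C)C
F8 | step 9 | (2S,6E,9E)-12-[2-(furan-3-yl)-1,3-dioxolan-2-yl]-2,6,10-trimethyldodeca-6,9-dien-1-ol | OC[C@@H](C)CCC/C(C)=C/C/C=C(\C)CCC1(c2ccoc2)OCCO1
F9 | step 9 | (2S,6E,9E)-12-[2-(furan-3-yl)-1,3-dioxolan-2-yl]-2,6,10-trimethyldodeca-6,9-dienal | O=C[C@@H](C)CCC/C(C)=C/C/C=C(\C)CCC1(c2ccoc2)OCCO1
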